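# Beta-collatolic acid by enol translactonization of alpha-collatolic acid: synthesis design

## The problem

Beta-collatolic acid (22) is a diaryl ether in which C8 of a 6-methoxy-3-pentylisocoumarin (ring A with its pyranone) is bound through oxygen to C5' of a benzoic acid ring (ring B) that carries the carboxyl on C1', hydroxyls on C2' and C4' and a 2-oxoheptyl arm on C6'. There is no stereocenter, so the difficulties are positional and chemical. The ether oxygen lies between two ortho substituents on each ring, which makes a late intermolecular aryl ether coupling unattractive. Both rings derive from the same unit, a benzoic acid flanked by a 2-oxoheptyl arm, and the synthesis must close the enol lactone on ring A while the identical arm of ring B stays a free keto acid. Several groups are fragile: the isocoumarin opens with hydroxide or alkoxide, the free 2,4-dihydroxybenzoic acid decarboxylates on heating or in strong acid, and both benzylic ketones enolize easily and attack any activated carboxyl beside them. The structure offers its own solution, because the lactone carbonyl C1 of ring A is ortho to the 2-oxoheptyl arm and ring B has a hydroxyl on C4' directly beside the ether carbon C5'. C1 can therefore be stored on the C4' oxygen as the seven-membered ester of a depsidone and handed to the enol oxygen at the end.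

## Retrosynthesis

**22 to 21.** The O2-C1 bond of the pyranone is cut and C1 is reconnected to the C4' oxygen, which gives alpha-collatolic acid 21. The neighbouring cuts are weaker. Lactonizing an open diaryl ether diacid would have to tell apart two carboxyls that each sit ortho to a 2-oxoheptyl arm, and an early isocoumarin would face every later basic step. In 21 only the ring A carboxyl is an activated aryl ester; the ring B carboxyl is a free acid. 21 is an isomer of 22, not a smaller compound, but it turns a chemoselectivity problem into a ring construction problem. The forward step needs mild base in a dry aprotic medium, so that the benzylic enolate oxygen is the only nucleophile that reaches C1.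

**21 to 20 to 19.** Two masks are removed. The ring B carboxyl is a benzyl ester in 20, because a methyl ester could not be cleaved late without opening the seven-membered ester. Both ketones are dioxolanes in 19. Acid hydrolysis comes first and hydrogenolysis second, so that 21 is obtained by filtration under neutral conditions.

**19 to 18.** The aryl ether bond O-C5' is cut, which leads to depside 18 with a free phenol on ring A and iodine on C5'. A direct oxidative coupling of an unhalogenated depside has no handle to choose between C3' and C5', both ortho to the ester oxygen. Ether formation before the ester would pair a hindered, electron-rich halide with a chelated salicylate phenol. With the ester in place the closure is an intramolecular Ullmann etherification to a seven-membered ring. The ketals are essential here. A ring A enolate would cleave the open depside ester, and a ring B enolate would O-arylate the neighbouring C-I bond to a benzofuran.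

**18 to 17 to 16 and 12.** The ester bond C1-O(C4') is cut into acid 16 and phenol 12, halves of similar size. The ring A phenol carries a 4-methoxybenzyl ether in 17 and 16. This is the one group that must leave while iodine, benzyl ester and ketals stay, so it is removed by oxidation, not by hydrogen or strong acid. Of the two hydroxyls of 12, the C4' hydroxyl is acylated; the C2' hydroxyl is chelated to the ester.

**12 to 11 to 10 to 9.** The C5'-I bond comes from electrophilic iodination of 11, para to the chelated hydroxyl and ortho to the free one. It is placed after the hydrogenolysis because an aryl iodide would not survive hydrogen over palladium. The benzyl ester of 11 is made by carboxylate alkylation of dihydroxy acid 10 with 2. Acid 10 comes from 9 by hydrogenolysis, and 9 from ester 8 by saponification.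

**16 to 15 to 14 to 13 to 8.** Ring A needs only functional group changes on the same ketal ester 8: hydrogenolysis to 13, methylation of the unchelated hydroxyl to 14, 4-methoxybenzylation to 15 and saponification to 16. Using 8 for both rings means the side chain is built once.

**8 to 7 to 3 and 5.** The benzylic C-C(=O) bond of the arm is cut. Lateral lithiation of the ortho-toluate 3 and acylation with Weinreb amide 5 gives ketone 7, which is ketalized at once to 8. Weinreb amide 5 comes from hexanoyl chloride 4, and 3 from methyl orsellinate 1 and two equivalents of benzyl bromide 2, one for each phenol. The forward reaction needs a single benzylic anion and an acyl donor that does not release the ketone under basic conditions.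

## Roads not taken

Alternative 1: Ring A is assembled on an aryne relay.
- Cut: three bonds at once, the ether bond O-C8 and the carbon bonds C8a-C1 and C4a-C4.
- Forward key step: fluoride releases a first aryne from 5-methoxy-2-(trimethylsilyl)-1,3-phenylene bis(triflate) A1. The phenoxide of the protected ring B phenol A2 adds at the future C8, and the aryl anion expels the second triflate. The new C8a-C4a aryne inserts into a C-C bond of diallyl malonate A3 to give homophthalate A4.
- Merits: very convergent. The aryloxy group directs the malonate carbon to C4a, so the substitution pattern of A4 is inherent. There is no detour through a seven-membered ring, and the two arms differ from the start.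
- Weak points: A2 needs an oxygen on C5' that the orsellinate skeleton lacks, and its phenoxide is flanked by two ortho groups. Two nucleophiles in one flask must each take their own aryne, and the anion of A3 can take the first one. A1 needs its own preparation. After A4 there still follow C4 acylation with 4, decarboxylation, lactonization and three kinds of deprotection.
- Comparison: this road is more convergent and shorter for ring A, and in that respect better. Against it the chosen plan sets bond formations that occur one at a time in well-understood steps, both halves from 1, and a chemoselectivity that is structural. It also passes through 21, itself a natural product.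

Alternative 2: Ring A is built from an open chain.
- Cut: the C8a-C4a bond.
- Forward key step: the open-chain beta-aryloxy enone ester A5 already carries the ring B oxygen on C8 as an enol ether. Mild base makes the C8a carbanion add to the C4a ketone, and loss of water aromatizes the ring to phenol A6 with a free hydroxyl on C6.
- Merits: the hindered aryl-oxygen bond is made early by addition-elimination, which is easier than a metal-mediated coupling between two doubly ortho-substituted positions. The single C6 hydroxyl can be methylated without any selectivity question.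
- Weak points: A5 is a polycarbonyl chain with several acidic sites. Claisen closure on the tert-butyl ester, pyranone formation through oxygen and loss of the ring B aryloxide from the vinylogous ester all compete. A5 itself is long to make. A6 still needs methylation, ester cleavage, ketal removal and lactonization, and its ring B ketone sits free beside a benzyl ester, so the two arms must again be told apart.
- Comparison: in forming the ether bond this road is better than the copper-mediated closure of the chosen plan. The chosen plan sets against it two intact aromatic rings from a commercial benzoate, no regiochemical question in ring formation, and fewer operations on sensitive polycarbonyl intermediates.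

Alternative 3: The isocoumarin is finished first and ring B is grown on its C8 oxygen.
- Cut: the C1'-C6' and C3'-C4' bonds of ring B.
- Forward key step: the alpha carbon of allyl acetoacetate A7 adds to the beta carbon of the alpha-aryloxy acrylate A8 (C1'-C6'). Its methyl carbon then condenses on the acrylate ester (C3'-C4') and closes cyclohexane-1,3-dione A9. Three stereocenters arise (racemic, all-trans expected) and are erased by the later dehydrogenation to the resorcinol.
- Merits: no diaryl ether coupling, because the O-C5' bond would come from a simple O-alkylation before ring B exists. There is no halogenation regiochemistry, and the two arms differ from the start.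
- Weak points: A8 is a poor Michael acceptor, with a donor oxygen on the alpha carbon and a bulky beta substituent. The alkoxide needed for the Claisen closure opens the enol lactone. In A9 the aryloxy group is alpha to a ketone and beta to the ester-bearing carbon, so enolization invites E1cB loss of the isocoumarin oxygen. The aromatization needs an oxidant next to benzylic positions.
- Comparison: this road avoids both the ether coupling and the positional question on ring B, which is a real advantage. The chosen plan sets against it a ring B that stays aromatic throughout and an enol lactone that appears only in the last step, so it never meets base or oxidant.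

Key step: step 18

Assumption: 21 and 22 are written as open keto acids; a lactol tautomer of the ring B keto acid unit would not change any step.

## Route

Step 1
Reactants: 1 methyl orsellinate (methyl 2,4-dihydroxy-6-methylbenzoate); 2 benzyl bromide (two equivalents are consumed, one per phenol)
Product: 3 methyl 2,4-bis(benzyloxy)-6-methylbenzoate
Conditions: BnBr (2.3 equiv), K2CO3 (3 equiv), DMF, 60 °C
Reagents that add atoms: benzyl bromide (the second equivalent of 2, which forms the second ether), BrCc1ccccc1
Why: Twofold Williamson etherification, one equivalent of 2 for each phenol; DMF and heat are needed for the chelated 2-hydroxyl. Benzyl ethers tolerate the amide base and the hydroxide used later.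

Step 2
Reactants: 4 hexanoyl chloride
Product: 5 N-methoxy-N-methylhexanamide
Conditions: MeNH(OMe)·HCl, Et3N, CH2Cl2, 0 °C to rt
Reagents that add atoms: N,O-dimethylhydroxylamine hydrochloride, CNOC.Cl
Why: Standard acylation of the hydroxylamine gives the Weinreb amide, an acyl donor that stops at the ketone stage.

Step 3
Reactants: 3 methyl 2,4-bis(benzyloxy)-6-methylbenzoate; 5 N-methoxy-N-methylhexanamide
Product: 7 methyl 2,4-bis(benzyloxy)-6-(2-oxoheptyl)benzoate, via lithiated toluate 6 (not isolated)
Conditions: LiN(iPr)2, THF, -78 °C; then 5, -78 to -40 °C; aq. NH4Cl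
Reagents that add atoms: none
Why: Lateral lithiation of an ortho-toluate followed by Weinreb acylation. The chelated tetrahedral adduct holds the ketone back until work-up, so neither double addition nor enol lactonization can occur in the basic medium.

Step 4
Reactants: 7 methyl 2,4-bis(benzyloxy)-6-(2-oxoheptyl)benzoate
Product: 8 methyl 2,4-bis(benzyloxy)-6-[(2-pentyl-1,3-dioxolan-2-yl)methyl]benzoate
Conditions: (TMSOCH2)2, TMSOTf (5 mol%), CH2Cl2, -78 to -20 °C; pyridine quench
Reagents that add atoms: 1,2-bis(trimethylsilyloxy)ethane, C[Si](C)(C)OCCO[Si](C)(C)C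
Why: Silyl-transfer ketalization under aprotic, low-temperature conditions masks the ketone without giving the keto ester the chance to close to an isocoumarin under protic acid and heat.

Step 5
Reactants: 8 methyl 2,4-bis(benzyloxy)-6-[(2-pentyl-1,3-dioxolan-2-yl)methyl]benzoate
Product: 9 2,4-bis(benzyloxy)-6-[(2-pentyl-1,3-dioxolan-2-yl)methyl]benzoic acid
Conditions: KOH, DMSO/H2O 4:1, 90 °C; then 1 M HCl to pH 4, 0 °C
Reagents that add atoms: potassium hydroxide, [K+].[OH-]
Why: Saponification of a doubly ortho-substituted methyl benzoate needs hydroxide in aqueous DMSO at elevated temperature; ketal and benzyl ethers are stable to base. Cold, mild acidification protects the ketal.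

Step 6
Reactants: 9 2,4-bis(benzyloxy)-6-[(2-pentyl-1,3-dioxolan-2-yl)methyl]benzoic acid
Product: 10 2,4-dihydroxy-6-[(2-pentyl-1,3-dioxolan-2-yl)methyl]benzoic acid
Conditions: H2 (1 atm), 10% Pd/C, EtOAc, rt
Reagents that add atoms: none
Why: Neutral hydrogenolysis of the benzyl ethers leaves the ketal intact. The dihydroxy acid should be kept at room temperature and used at once to avoid decarboxylation.

Step 7
Reactants: 10 2,4-dihydroxy-6-[(2-pentyl-1,3-dioxolan-2-yl)methyl]benzoic acid; 2 benzyl bromide
Product: 11 benzyl 2,4-dihydroxy-6-[(2-pentyl-1,3-dioxolan-2-yl)methyl]benzoate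
Conditions: BnBr (1.05 equiv), KHCO3, DMF, rt
Reagents that add atoms: none
Why: Hydrogencarbonate ionizes only the carboxylic acid, so SN2 alkylation with one equivalent of 2 gives the benzyl ester and leaves both phenols free. This is the standard way to benzyl esters of resorcylic acids.

Step 8
Reactants: 11 benzyl 2,4-dihydroxy-6-[(2-pentyl-1,3-dioxolan-2-yl)methyl]benzoate
Product: 12 benzyl 2,4-dihydroxy-5-iodo-6-[(2-pentyl-1,3-dioxolan-2-yl)methyl]benzoate (iodine between the 4-hydroxyl and the side chain)
Conditions: NIS (1.0 equiv), MeCN, -10 to 0 °C, dark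
Reagents that add atoms: N-iodosuccinimide, O=C1CCC(=O)N1I
Why: Electrophilic aromatic iodination of a 6-alkyl-2,4-dihydroxybenzoate is expected para to the chelated 2-hydroxyl and ortho to the free 4-hydroxyl. This is the position taken in halogenations of related resorcylates. The neutral reagent spares the ketal.

Step 9
Reactants: 8 methyl 2,4-bis(benzyloxy)-6-[(2-pentyl-1,3-dioxolan-2-yl)methyl]benzoate
Product: 13 methyl 2,4-dihydroxy-6-[(2-pentyl-1,3-dioxolan-2-yl)methyl]benzoate
Conditions: H2 (1 atm), 10% Pd/C, EtOAc, rt
Reagents that add atoms: none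
Why: Hydrogenolysis of both benzyl ethers; ester and ketal are untouched.

Step 10
Reactants: 13 methyl 2,4-dihydroxy-6-[(2-pentyl-1,3-dioxolan-2-yl)methyl]benzoate
Product: 14 methyl 2-hydroxy-4-methoxy-6-[(2-pentyl-1,3-dioxolan-2-yl)methyl]benzoate
Conditions: MeI (1.1 equiv), K2CO3, acetone, rt to 40 °C
Reagents that add atoms: iodomethane, CI
Why: Selective Williamson methylation of the 4-hydroxyl. The 2-hydroxyl is hydrogen-bonded to the ester carbonyl and reacts much more slowly, as in the known monomethylation of orsellinates.

Step 11
Reactants: 14 methyl 2-hydroxy-4-methoxy-6-[(2-pentyl-1,3-dioxolan-2-yl)methyl]benzoate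
Product: 15 methyl 4-methoxy-2-[(4-methoxybenzyl)oxy]-6-[(2-pentyl-1,3-dioxolan-2-yl)methyl]benzoate
Conditions: 4-methoxybenzyl chloride, K2CO3, Bu4NI (cat.), DMF, 60 °C
Reagents that add atoms: 4-methoxybenzyl chloride, COc1ccc(CCl)cc1
Why: Williamson etherification of the chelated phenol under forcing conditions. The 4-methoxybenzyl ether can later be removed by oxidation in the presence of aryl iodide, benzyl ester and ketals.

Step 12
Reactants: 15 methyl 4-methoxy-2-[(4-methoxybenzyl)oxy]-6-[(2-pentyl-1,3-dioxolan-2-yl)methyl]benzoate
Product: 16 4-methoxy-2-[(4-methoxybenzyl)oxy]-6-[(2-pentyl-1,3-dioxolan-2-yl)methyl]benzoic acid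
Conditions: KOH, DMSO/H2O 4:1, 90 °C; then 1 M HCl to pH 5, 0 °C
Reagents that add atoms: potassium hydroxide, [K+].[OH-]
Why: Saponification of the hindered methyl ester as in step 5; both ethers and the ketal are base-stable, and the cold, weakly acidic work-up protects ketal and 4-methoxybenzyl ether.

Step 13
Reactants: 16 4-methoxy-2-[(4-methoxybenzyl)oxy]-6-[(2-pentyl-1,3-dioxolan-2-yl)methyl]benzoic acid; 12 benzyl 2,4-dihydroxy-5-iodo-6-[(2-pentyl-1,3-dioxolan-2-yl)methyl]benzoate
Product: 17 benzyl 2-hydroxy-5-iodo-4-({4-methoxy-2-[(4-methoxybenzyl)oxy]-6-[(2-pentyl-1,3-dioxolan-2-yl)methyl]benzoyl}oxy)-6-[(2-pentyl-1,3-dioxolan-2-yl)methyl]benzoate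
Conditions: DCC, DMAP (0.2 equiv), CH2Cl2, 0 °C to rt
Reagents that add atoms: none
Why: Steglich esterification, the usual depside coupling. The 4-hydroxyl of 12 is the more acidic and unchelated one and is acylated, while the 2-hydroxyl stays hydrogen-bonded to the benzyl ester. The neutral conditions spare both ketals.

Step 14
Reactants: 17 (the protected depside of step 13)
Product: 18 benzyl 2-hydroxy-4-({2-hydroxy-4-methoxy-6-[(2-pentyl-1,3-dioxolan-2-yl)methyl]benzoyl}oxy)-5-iodo-6-[(2-pentyl-1,3-dioxolan-2-yl)methyl]benzoate
Conditions: DDQ, CH2Cl2/pH 7 phosphate buffer 10:1, rt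
Reagents that add atoms: none
Why: Oxidative cleavage of the 4-methoxybenzyl ether by hydride abstraction and hydrolysis of the oxocarbenium ion. Iodide, benzyl ester, aryl ester and the buffered ketals are not affected.

Step 15
Reactants: 18 (the iodo depside phenol of step 14)
Product: 19 benzyl 8-hydroxy-3-methoxy-11-oxo-1,6-bis[(2-pentyl-1,3-dioxolan-2-yl)methyl]-11H-dibenzo[b,e][1,4]dioxepine-7-carboxylate (bis-ketal of benzyl alpha-collatolate)
Conditions: CuI (0.3 equiv), N,N-dimethylglycine hydrochloride (0.6 equiv), Cs2CO3 (3 equiv), 1,4-dioxane (0.005 M), 90 °C, argon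
Reagents that add atoms: none
Why: Intramolecular Ullmann diaryl ether synthesis. The ester tether holds the ring A phenoxide beside the C5'-I bond and the seven-membered depsidone closes. The ester carbonyl is shielded by two ortho substituents and deactivated by the ortho phenoxide, and with both ketones masked no enolate can cleave the ester or attack the iodide.

Step 16
Reactants: 19 (the bis-ketal depsidone of step 15)
Product: 20 benzyl 8-hydroxy-3-methoxy-11-oxo-1,6-bis(2-oxoheptyl)-11H-dibenzo[b,e][1,4]dioxepine-7-carboxylate (benzyl alpha-collatolate)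
Conditions: 2 M HCl/THF 1:4, rt
Reagents that add atoms: water, O
Why: Acid hydrolysis of both dioxolanes. The hindered depsidone ester and the benzyl ester are stable to dilute aqueous acid at room temperature.

Step 17
Reactants: 20 benzyl alpha-collatolate
Product: 21 alpha-collatolic acid (8-hydroxy-3-methoxy-11-oxo-1,6-bis(2-oxoheptyl)-11H-dibenzo[b,e][1,4]dioxepine-7-carboxylic acid)
Conditions: H2 (1 atm), 10% Pd/C, EtOAc, rt
Reagents that add atoms: none
Why: Neutral hydrogenolysis of the benzyl ester, the standard last deprotection of depsidone acids. The aliphatic ketones and the aryl ester are not reduced under these conditions.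

Step 18
Reactants: 21 alpha-collatolic acid
Product: 22 beta-collatolic acid (2,4-dihydroxy-5-[(6-methoxy-1-oxo-3-pentyl-1H-isochromen-8-yl)oxy]-6-(2-oxoheptyl)benzoic acid)
Conditions: K2CO3 (4 equiv), dry DMF, 25 °C; then cold 1 M HCl; crystallization
Reagents that add atoms: none
Why: K2CO3 ionizes the carboxylic acid and the C2' phenol and reversibly deprotonates the benzylic CH2 of the ring A arm, the only arm with an acyl donor beside it. The (Z)-enolate oxygen adds to the depsidone carbonyl C1 in a 6-exo-trig closure, and the tetrahedral intermediate expels the C4' phenoxide, so the O2-C1 bond forms as the seven-membered ring opens. The closest known reactions are the enol lactonization of 2-(2-oxoalkyl)benzoic acid derivatives to isocoumarins and the opening of depsidone lactones by oxygen nucleophiles. The transfer should run downhill, because a strained, twisted aryl ester is exchanged for a planar conjugated 2-benzopyran-1-one and a phenoxide para to the carboxyl group. No stereocenter is formed. Chemoselectivity between the two identical arms is set by the substrate, since the ring B arm has only a carboxylate as neighbour. O-acylation is secured by geometry, since the benzylic carbon cannot reach C1 and the remote alpha-CH2 is not deprotonated by carbonate. The dry aprotic solvent keeps hydroxide and alkoxide away from C1.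

## Compound list

1 | methyl orsellinate (methyl 2,4-dihydroxy-6-methylbenzoate) | COC(=O)c1c(C)cc(O)cc1O | starting material
2 | benzyl bromide | BrCc1ccccc1 | starting material
3 | methyl 2,4-bis(benzyloxy)-6-methylbenzoate | COC(=O)c1c(C)cc(OCc2ccccc2)cc1OCc1ccccc1 | intermediate
4 | hexanoyl chloride | CCCCCC(=O)Cl | starting material
5 | N-methoxy-N-methylhexanamide | CCCCCC(=O)N(C)OC | intermediate
6 | methyl 2,4-bis(benzyloxy)-6-(lithiomethyl)benzoate (lithiated toluate, not isolated) | [Li]Cc1cc(OCc2ccccc2)cc(OCc2ccccc2)c1C(=O)OC | intermediate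
7 | methyl 2,4-bis(benzyloxy)-6-(2-oxoheptyl)benzoate | CCCCCC(=O)Cc1cc(OCc2ccccc2)cc(OCc2ccccc2)c1C(=O)OC | intermediate
8 | methyl 2,4-bis(benzyloxy)-6-[(2-pentyl-1,3-dioxolan-2-yl)methyl]benzoate | CCCCCC1(Cc2cc(OCc3ccccc3)cc(OCc3ccccc3)c2C(=O)OC)OCCO1 | intermediate
9 | 2,4-bis(benzyloxy)-6-[(2-pentyl-1,3-dioxolan-2-yl)methyl]benzoic acid | CCCCCC1(Cc2cc(OCc3ccccc3)cc(OCc3ccccc3)c2C(=O)O)OCCO1 | intermediate
10 | 2,4-dihydroxy-6-[(2-pentyl-1,3-dioxolan-2-yl)methyl]benzoic acid | CCCCCC1(Cc2cc(O)cc(O)c2C(=O)O)OCCO1 | intermediate
11 | benzyl 2,4-dihydroxy-6-[(2-pentyl-1,3-dioxolan-2-yl)methyl]benzoate | CCCCCC1(Cc2cc(O)cc(O)c2C(=O)OCc2ccccc2)OCCO1 | intermediate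
12 | benzyl 2,4-dihydroxy-5-iodo-6-[(2-pentyl-1,3-dioxolan-2-yl)methyl]benzoate | CCCCCC1(Cc2c(I)c(O)cc(O)c2C(=O)OCc2ccccc2)OCCO1 | intermediate
13 | methyl 2,4-dihydroxy-6-[(2-pentyl-1,3-dioxolan-2-yl)methyl]benzoate | CCCCCC1(Cc2cc(O)cc(O)c2C(=O)OC)OCCO1 | intermediate
14 | methyl 2-hydroxy-4-methoxy-6-[(2-pentyl-1,3-dioxolan-2-yl)methyl]benzoate | CCCCCC1(Cc2cc(OC)cc(O)c2C(=O)OC)OCCO1 | intermediate
15 | methyl 4-methoxy-2-[(4-methoxybenzyl)oxy]-6-[(2-pentyl-1,3-dioxolan-2-yl)methyl]benzoate | CCCCCC1(Cc2cc(OC)cc(OCc3ccc(OC)cc3)c2C(=O)OC)OCCO1 | intermediate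
16 | 4-methoxy-2-[(4-methoxybenzyl)oxy]-6-[(2-pentyl-1,3-dioxolan-2-yl)methyl]benzoic acid | CCCCCC1(Cc2cc(OC)cc(OCc3ccc(OC)cc3)c2C(=O)O)OCCO1 | intermediate
17 | benzyl 2-hydroxy-5-iodo-4-({4-methoxy-2-[(4-methoxybenzyl)oxy]-6-[(2-pentyl-1,3-dioxolan-2-yl)methyl]benzoyl}oxy)-6-[(2-pentyl-1,3-dioxolan-2-yl)methyl]benzoate | CCCCCC1(Cc2cc(OC)cc(OCc3ccc(OC)cc3)c2C(=O)Oc2cc(O)c(C(=O)OCc3ccccc3)c(CC3(CCCCC)OCCO3)c2I)OCCO1 | intermediate
18 | benzyl 2-hydroxy-4-({2-hydroxy-4-methoxy-6-[(2-pentyl-1,3-dioxolan-2-yl)methyl]benzoyl}oxy)-5-iodo-6-[(2-pentyl-1,3-dioxolan-2-yl)methyl]benzoate | CCCCCC1(Cc2cc(OC)cc(O)c2C(=O)Oc2cc(O)c(C(=O)OCc3ccccc3)c(CC3(CCCCC)OCCO3)c2I)OCCO1 | intermediate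
19 | benzyl 8-hydroxy-3-methoxy-11-oxo-1,6-bis[(2-pentyl-1,3-dioxolan-2-yl)methyl]-11H-dibenzo[b,e][1,4]dioxepine-7-carboxylate | CCCCCC1(Cc2cc(OC)cc3Oc4c(CC5(CCCCC)OCCO5)c(C(=O)OCc5ccccc5)c(O)cc4OC(=O)c23)OCCO1 | intermediate
20 | benzyl alpha-collatolate (benzyl 8-hydroxy-3-methoxy-11-oxo-1,6-bis(2-oxoheptyl)-11H-dibenzo[b,e][1,4]dioxepine-7-carboxylate) | CCCCCC(=O)Cc1cc(OC)cc2Oc3c(CC(=O)CCCCC)c(C(=O)OCc4ccccc4)c(O)cc3OC(=O)c12 | intermediate
21 | alpha-collatolic acid | CCCCCC(=O)Cc1cc(OC)cc2Oc3c(CC(=O)CCCCC)c(C(=O)O)c(O)cc3OC(=O)c12 | intermediate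
22 | beta-collatolic acid | CCCCCC(=O)Cc1c(Oc2cc(OC)cc3cc(CCCCC)oc(=O)c23)c(O)cc(O)c1C(=O)O | target

## Step count and least certain steps

Total: 18 steps. Longest linear sequence: 13 steps (steps 1, 3, 4, 5, 6, 7, 8, 13, 14, 15, 16, 17, 18; the ring A branch through steps 9 to 12 is equally long).

**Step 18 (key step).**
- Risk: hydrolytic opening of the depsidone ester by traces of water, which would leave a ring A carboxylate that cannot lactonize under base. Enolization may also be slow, because the substrate is already a dianion.
- Fallback: the same O2-C1 bond is made in two stages from 20. LiOH in aqueous THF at 0 °C opens the strained aryl ester to the seco acid, 2-{[3-(benzyloxycarbonyl)-4,6-dihydroxy-2-(2-oxoheptyl)phenyl]oxy}-4-methoxy-6-(2-oxoheptyl)benzoic acid F1. Trifluoroacetic anhydride then closes the ring A keto acid by dehydrative enol lactonization to benzyl beta-collatolate F2. Here only ring A has a free carboxyl, and the ring B benzyl ester is no acyl donor. Hydrogenolysis of F2 over Pd/C returns to the route at 22.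

**Step 15.**
- Risk: slow insertion of copper into the hindered, electron-rich C5'-I bond, with protodeiodination and intermolecular acyl transfer at 90 °C competing.
- Fallback: the ring is closed without a halogen by oxidative phenol coupling. From 11 and 16, carbodiimide esterification gives the iodine-free protected depside F3. DDQ removes the 4-methoxybenzyl ether to give the depside diphenol F4. MnO2 in chloroform then couples the ring A phenol oxygen to C5', para to the C2' hydroxyl. This is the classical oxidative cyclization of depsides to depsidones, and it returns to the route at 19.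

**Step 8.**
- Risk: poor positional selectivity between C3' and C5', and double iodination. The bulky ketal arm beside C5' may divert the electrophile to C3', and either iodide could later close a depsidone.
- Fallback: the iodine is placed before the arm on a bis-ether, where substitution ortho to the methyl group and away from the position between two alkoxy groups is the rule. From 1, two equivalents of 4-methoxybenzyl chloride and K2CO3 give methyl 2,4-bis[(4-methoxybenzyl)oxy]-6-methylbenzoate F5. NIS gives methyl 3-iodo-4,6-bis[(4-methoxybenzyl)oxy]-2-methylbenzoate F6. Lateral lithiation and acylation with 5 give the keto ester F7. Ketalization gives the dioxolane ester F8, saponification the acid F9, and alkylation with 2 the benzyl ester F10. DDQ removes both ethers and returns to the route at 12.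

**Step 13.**
- Risk: slow acyl transfer between a doubly ortho-substituted acid and an ortho-iodophenol, which allows rearrangement of the activated acid to the N-acylurea or acylation of the wrong hydroxyl.
- Fallback: the acid is activated separately under neutral conditions. From 16, 1-chloro-N,N,2-trimethylpropenylamine gives the acid chloride, 4-methoxy-2-[(4-methoxybenzyl)oxy]-6-[(2-pentyl-1,3-dioxolan-2-yl)methyl]benzoyl chloride F11. Adding it to 12 with Et3N and DMAP returns to the route at 17.

**Step 14.**
- Risk: sluggish oxidation of a phenolic 4-methoxybenzyl ether, with over-oxidation of the electron-rich rings or ketal loss caused by the acidic hydroquinone.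
- Fallback: the protecting group is left out. From 14, saponification gives 2-hydroxy-4-methoxy-6-[(2-pentyl-1,3-dioxolan-2-yl)methyl]benzoic acid F12. Its chelated hydroxyl is a poor nucleophile, so direct carbodiimide coupling with 12 returns to the route at 18 and skips 15, 16 and 17.

## Further compounds

F1 | step 18 | 2-{[3-(benzyloxycarbonyl)-4,6-dihydroxy-2-(2-oxoheptyl)phenyl]oxy}-4-methoxy-6-(2-oxoheptyl)benzoic acid | CCCCCC(=O)Cc1cc(OC)cc(Oc2c(O)cc(O)c(C(=O)OCc3ccccc3)c2CC(=O)CCCCC)c1C(=O)O
F2 | step 18 | benzyl beta-collatolate | CCCCCC(=O)Cc1c(Oc2cc(OC)cc3cc(CCCCC)oc(=O)c23)c(O)cc(O)c1C(=O)OCc1ccccc1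
F3 | step 15 | benzyl 2-hydroxy-4-({4-methoxy-2-[(4-methoxybenzyl)oxy]-6-[(2-pentyl-1,3-dioxolan-2-yl)methyl]benzoyl}oxy)-6-[(2-pentyl-1,3-dioxolan-2-yl)methyl]benzoate | CCCCCC1(Cc2cc(OC)cc(OCc3ccc(OC)cc3)c2C(=O)Oc2cc(O)c(C(=O)OCc3ccccc3)c(CC3(CCCCC)OCCO3)c2)OCCO1
F4 | step 15 | benzyl 2-hydroxy-4-({2-hydroxy-4-methoxy-6-[(2-pentyl-1,3-dioxolan-2-yl)methyl]benzoyl}oxy)-6-[(2-pentyl-1,3-dioxolan-2-yl)methyl]benzoate | CCCCCC1(Cc2cc(OC)cc(O)c2C(=O)Oc2cc(O)c(C(=O)OCc3ccccc3)c(CC3(CCCCC)OCCO3)c2)OCCO1
F5 | step 8 | methyl 2,4-bis[(4-methoxybenzyl)oxy]-6-methylbenzoate | COC(=O)c1c(C)cc(OCc2ccc(OC)cc2)cc1OCc1ccc(OC)cc1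
F6 | step 8 | methyl 3-iodo-4,6-bis[(4-methoxybenzyl)oxy]-2-methylbenzoate | COC(=O)c1c(C)c(I)c(OCc2ccc(OC)cc2)cc1OCc1ccc(OC)cc1
F7 | step 8 | methyl 3-iodo-4,6-bis[(4-methoxybenzyl)oxy]-2-(2-oxoheptyl)benzoate | CCCCCC(=O)Cc1c(I)c(OCc2ccc(OC)cc2)cc(OCc2ccc(OC)cc2)c1C(=O)OC
F8 | step 8 | methyl 3-iodo-4,6-bis[(4-methoxybenzyl)oxy]-2-[(2-pentyl-1,3-dioxolan-2-yl)methyl]benzoate | CCCCCC1(Cc2c(I)c(OCc3ccc(OC)cc3)cc(OCc3ccc(OC)cc3)c2C(=O)OC)OCCO1
F9 | step 8 | 3-iodo-4,6-bis[(4-methoxybenzyl)oxy]-2-[(2-pentyl-1,3-dioxolan-2-yl)methyl]benzoic acid | CCCCCC1(Cc2c(I)c(OCc3ccc(OC)cc3)cc(OCc3ccc(OC)cc3)c2C(=O)O)OCCO1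
F10 | step 8 | benzyl 3-iodo-4,6-bis[(4-methoxybenzyl)oxy]-2-[(2-pentyl-1,3-dioxolan-2-yl)methyl]benzoate | CCCCCC1(Cc2c(I)c(OCc3ccc(OC)cc3)cc(OCc3ccc(OC)cc3)c2C(=O)OCc2ccccc2)OCCO1
F11 | step 13 | 4-methoxy-2-[(4-methoxybenzyl)oxy]-6-[(2-pentyl-1,3-dioxolan-2-yl)methyl]benzoyl chloride | CCCCCC1(Cc2cc(OC)cc(OCc3ccc(OC)cc3)c2C(=O)Cl)OCCO1
F12 | step 14 | 2-hydroxy-4-methoxy-6-[(2-pentyl-1,3-dioxolan-2-yl)methyl]benzoic acid | CCCCCC1(Cc2cc(OC)cc(O)c2C(=O)O)OCCO1
A1 | alternative 1 | 5-methoxy-2-(trimethylsilyl)-1,3-phenylene bis(trifluoromethanesulfonate) | COc1cc(OS(=O)(=O)C(F)(F)F)c([Si](C)(C)C)c(OS(=O)(=O)C(F)(F)F)c1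
A2 | alternative 1 | benzyl 4,6-bis(benzyloxy)-3-hydroxy-2-[(2-pentyl-1,3-dioxolan-2-yl)methyl]benzoate | CCCCCC1(Cc2c(O)c(OCc3ccccc3)cc(OCc3ccccc3)c2C(=O)OCc2ccccc2)OCCO1
A3 | alternative 1 | diallyl malonate | C=CCOC(=O)CC(=O)OCC=C
A4 | alternative 1 | diallyl 3-aryloxy-5-methoxyhomophthalate (aryl is the protected ring B with its ketone as dioxolane) | CCCCCC1(Cc2c(Oc3cc(OC)cc(CC(=O)OCC=C)c3C(=O)OCC=C)c(OCc3ccccc3)cc(OCc3ccccc3)c2C(=O)OCc2ccccc2)OCCO1
A5 | alternative 2 | tert-butyl 3-aryloxy-5,7-dioxo-8-(2-pentyl-1,3-dioxolan-2-yl)oct-3-enoate (aryl is the tribenzyl-protected ring B; alkene geometry not defined) | CCCCCC1(CC(=O)CC(=O)C=C(CC(=O)OC(C)(C)C)Oc2c(CC(=O)CCCCC)c(C(=O)OCc3ccccc3)c(OCc3ccccc3)cc2OCc2ccccc2)OCCO1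
A6 | alternative 2 | tert-butyl 2-aryloxy-4-hydroxy-6-[(2-pentyl-1,3-dioxolan-2-yl)methyl]benzoate (aryl is the tribenzyl-protected ring B) | CCCCCC1(Cc2cc(O)cc(Oc3c(CC(=O)CCCCC)c(C(=O)OCc4ccccc4)c(OCc4ccccc4)cc3OCc3ccccc3)c2C(=O)OC(C)(C)C)OCCO1
A7 | alternative 3 | allyl acetoacetate | CC(=O)CC(=O)OCC=C
A8 | alternative 3 | methyl 2-[(6-methoxy-1-oxo-3-pentyl-1H-isochromen-8-yl)oxy]-4-(2-pentyl-1,3-dioxolan-2-yl)but-2-enoate (methyl ester assumed; alkene geometry not defined) | COC(=O)C(Oc1cc(OC)cc2cc(CCCCC)oc(=O)c12)=CCC1(CCCCC)OCCO1
A9 | alternative 3 | allyl 3-aryloxy-4,6-dioxo-2-[(2-pentyl-1,3-dioxolan-2-yl)methyl]cyclohexane-1-carboxylate (racemic, expected all-trans isomer drawn as one enantiomer; aryl is the isocoumarin) | CCCCCC1(C[C@@H]2[C@@H](Oc3cc(OC)cc4cc(CCCCC)oc(=O)c34)C(=O)CC(=O)[C@H]2C(=O)OCC=C)OCCO1
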